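Numbering: decalin C1 (CHMe), C2 (quaternary, Me and CH2–ring C), C3, C4, C4a (angular Me), C5(Me)=C6, C7, C8, C8a (H); ring C is C1′ (C(OH)CO2Me), C2′ (CH), C3′ (C=O), C4′ (C–OMe), C5′ (=CH).
Cuts, in retrosynthetic order: CH2–C2′ (conjugate addition of a decalinylmethyl Grignard reagent to a preformed cyclopentenone), C1–CH3 (back to a C1 ketone), C4a–C8a and C7–C8 together, then C2–C3 and C2–CH3 (two enolate alkylations).
Enabling feature: ring A is a cyclohexene (C4a–C5=C6–C7–C8–C8a), and its C5=C6 bond marks it as the Diels–Alder adduct of diene C4a=C5–C6=C7 and dienophile C8=C8a. C1, next to C8a, can be the activating carbonyl, and C1–C2–C3–C4 is the four-atom tether that becomes ring B.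
Forward order: stereodefined dienyl iodide, quaternary β-keto ester, trienone, rings A and B in one step, C1 methyl; ring C is made separately, joined, and oxidised to the diosphenol methyl ether.
Stereochemistry: C2 comes from ethyl (R)-3-hydroxybutanoate (two Fráter–Seebach alkylations, carbinol then oxidised away). C4a and C8a follow from C2 through a chelated chair, tether-exo transition state. C1 is set by hydrogenation from the α face, C1′ by an amine-catalysed acetone aldol, and C2′ by addition anti to the C1′ silyloxy group.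

Key step: step 11

Assumption: the quinine-derived primary amine of step 16 is taken to give the R carbinol 23; if the sense is opposite, its quinidine-derived pseudoenantiomer takes its place and nothing else changes.
Shorthand: Dm = [(1R,2R,4aS,8aS)-1,2,4a,5-tetramethyl-1,2,3,4,4a,7,8,8a-octahydronaphthalen-2-yl]methyl; TBS = tert-butyldimethylsilyl; TMS = trimethylsilyl.

Step 1
Reactants: 1 but-3-yn-1-ol
Product: 2 pent-2-yne-1,5-diol
Conditions: n-BuLi (2.1 equiv), THF, −78 → 0 °C; (CH2O)n, 0 °C → rt; H2O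
Reagents that add atoms: formaldehyde (as paraformaldehyde), C=O
Why: Hydroxymethylation of a lithium acetylide, with the alcohol carried as its lithium alkoxide, is a standard C–C bond formation and creates no stereocentre.

Step 2
Reactants: 2 pent-2-yne-1,5-diol
Product: 4 (2Z)-3-iodo-2-methylpent-2-ene-1,5-diol, via alkenylmagnesium bromide 3 (not isolated)
Conditions: MeMgBr (4 equiv), CuI (20 mol %), THF–Et2O, 0 °C → reflux; I2, −30 → 0 °C; H2O
Reagents that add atoms: methylmagnesium bromide, C[Mg]Br; iodine, II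
Why: Copper-catalysed anti-carbomagnesiation of a propargylic alcohol puts the methyl group on the carbon next to CH2O and holds magnesium on the far alkyne carbon cis to CH2O in a five-membered alkoxide chelate (the second alkoxide can bind the same magnesium), and iodinolysis keeps this geometry.

Step 3
Reactants: 4 (2Z)-3-iodo-2-methylpent-2-ene-1,5-diol
Product: 5 (2E)-2,3-dimethylpent-2-ene-1,5-diol
Conditions: MeZnCl (3.5 equiv), Pd(PPh3)4 (5 mol %), THF, 0 → 50 °C; H2O
Reagents that add atoms: methylzinc chloride, C[Zn]Cl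
Why: Negishi coupling of an alkenyl iodide runs with retention, so the new methyl group stays cis to CH2OH and the tetrasubstituted alkene is formed as the single E isomer.

Step 4
Reactants: 5 (2E)-2,3-dimethylpent-2-ene-1,5-diol
Product: 6 (2E)-5-hydroxy-2,3-dimethylpent-2-enal
Conditions: MnO2 (excess), CH2Cl2, rt
Reagents that add atoms: none
Why: MnO2 oxidises only the allylic alcohol, and the trans placement of CHO and the hydroxyethyl arm rules out lactol formation.

Step 5
Reactants: 6 (2E)-5-hydroxy-2,3-dimethylpent-2-enal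
Product: 7 (3E)-3,4-dimethylhexa-3,5-dien-1-ol
Conditions: Ph3PCH3Br, KHMDS (2.3 equiv each), THF, −78 → 0 °C
Reagents that add atoms: methyltriphenylphosphonium bromide, C[P+](c1ccccc1)(c1ccccc1)c1ccccc1.[Br-]
Why: Wittig methylenation of the enal (excess ylide covers the free hydroxyl) builds the terminal vinyl group without touching the tetrasubstituted double bond.

Step 6
Reactants: 7 (3E)-3,4-dimethylhexa-3,5-dien-1-ol
Product: 8 (3E)-6-iodo-3,4-dimethylhexa-1,3-diene
Conditions: I2, PPh3, imidazole, CH2Cl2, 0 °C, dark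
Reagents that add atoms: iodine, II
Why: Appel-type iodination of an unhindered primary alcohol under neutral conditions leaves the diene intact.

Step 7
Reactants: 8 (3E)-6-iodo-3,4-dimethylhexa-1,3-diene; 9 ethyl (3R)-3-hydroxybutanoate
Product: 10 ethyl (2R,5E)-2-[(1R)-1-hydroxyethyl]-5,6-dimethylocta-5,7-dienoate
Conditions: LDA (2.2 equiv), THF, −78 → −20 °C; 8, DMPU, −78 → 0 °C; H2O
Reagents that add atoms: none
Why: Fráter–Seebach alkylation, in which the lithium alkoxide–enolate dianion is a rigid chelate that the primary iodide attacks on the face away from the carbinol methyl group, gives the anti (2R) product.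

Step 8
Reactants: 10 ethyl (2R,5E)-2-[(1R)-1-hydroxyethyl]-5,6-dimethylocta-5,7-dienoate
Product: 11 ethyl (2S,5E)-2-[(1R)-1-hydroxyethyl]-2,5,6-trimethylocta-5,7-dienoate
Conditions: LDA (2.3 equiv), THF, −78 → 0 °C; MeI, DMPU, −78 → −20 °C; H2O
Reagents that add atoms: iodomethane, CI
Why: In this second Fráter–Seebach alkylation the same chelate face takes up the small, reactive methyl iodide, so the quaternary centre forms as 2S, with methyl on the face the chain had entered and the chain moved to the other side.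

Step 9
Reactants: 11 ethyl (2S,5E)-2-[(1R)-1-hydroxyethyl]-2,5,6-trimethylocta-5,7-dienoate
Product: 12 ethyl (2S,5E)-2-acetyl-2,5,6-trimethylocta-5,7-dienoate
Conditions: Dess–Martin periodinane, CH2Cl2, 0 °C → rt
Reagents that add atoms: none
Why: Dess–Martin oxidation removes the now spent carbinol centre under neutral conditions, and the quaternary α-carbon cannot epimerise.

Step 10
Reactants: 12 ethyl (2S,5E)-2-acetyl-2,5,6-trimethylocta-5,7-dienoate
Product: 15 ethyl (2S,5E)-2-acryloyl-2,5,6-trimethylocta-5,7-dienoate [= (4S,7E)-4-ethoxycarbonyl-4,7,8-trimethyldeca-1,7,9-trien-3-one], via Mannich base 13 (not isolated), via trimethylammonium iodide 14 (not isolated)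
Conditions: LiHMDS, THF, −78 °C; CH2=NMe2+ I−, −78 → 0 °C; MeI, Et2O, 0 °C; aq. NaHCO3–CH2Cl2, 0 °C
Reagents that add atoms: dimethyl(methylidene)ammonium iodide, C=[N+](C)C.[I-]
Why: In this Mannich methylenation only the methyl group of the ketone can be enolised, the enolate adds to the iminium salt, and quaternisation followed by mild E1cB elimination releases the vinyl ketone below room temperature, where the hindered diene does not yet cyclise.

Step 11
Reactants: 15 ethyl (2S,5E)-2-acryloyl-2,5,6-trimethylocta-5,7-dienoate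
Product: 16 ethyl (2S,4aS,8aR)-2,4a,5-trimethyl-1-oxo-1,2,3,4,4a,7,8,8a-octahydronaphthalene-2-carboxylate (trans-fused)
Conditions: Me2AlCl (2.2 equiv), CH2Cl2, −78 → −30 °C; cold aqueous quench
Reagents that add atoms: none
Why: This is the intramolecular [4+2] cycloaddition of a 1,7,9-decatrien-3-one, the known route to 1-octalones, run on the two-point aluminium chelate of the β-keto ester (the activation mode familiar from other 1,3-dicarbonyl dienophiles); it is concerted but strongly asynchronous, the enone β-carbon bonding first to the unsubstituted diene end (C7–C8) and the crowded C4a–C8a bond closing late, in line with the ortho rule. Ring A is the new cyclohexene of the cycloadduct, and ring B (C8a, C1, C2, C3, C4, C4a) closes at the same time as the tether ring through a chair. C8a is controlled by C2: chelation keeps the ester carbonyl coplanar to the ketone, hence equatorial in that chair, the C2 methyl is axial, and only one face of the enone can then be reached. C4a is controlled by the exo or endo placement of the tether carbonyl: exo puts H8a anti to the C4a methyl (trans fusion), whereas endo would force the aluminium-bound oxygen of the s-cis enone directly under the C5 methyl of the diene, so this methyl acts as a steric directing group against the usual endo preference. The step thus needs exo over endo, the chelated chair over the unchelated one, and cycloaddition over proton loss from the cation-like terminus, and the alkylaluminium halide also scavenges protons. The mixture is quenched cold because C8a stays epimerisable and the cis ketone is not the less stable isomer.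

Step 12
Reactants: 16 ethyl (2S,4aS,8aR)-2,4a,5-trimethyl-1-oxo-1,2,3,4,4a,7,8,8a-octahydronaphthalene-2-carboxylate
Product: 17 ethyl (2S,4aS,8aS)-2,4a,5-trimethyl-1-methylidene-1,2,3,4,4a,7,8,8a-octahydronaphthalene-2-carboxylate
Conditions: Zn, CH2Br2, TiCl4, THF–CH2Cl2, 0 °C → rt
Reagents that add atoms: dibromomethane, BrCBr
Why: Takai–Lombardo methylenation is non-basic, spares esters and is the usual choice for hindered ketones that carry an epimerisable α-centre, so C8a is kept.

Step 13
Reactants: 17 ethyl (2S,4aS,8aS)-2,4a,5-trimethyl-1-methylidene-1,2,3,4,4a,7,8,8a-octahydronaphthalene-2-carboxylate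
Product: 18 ethyl (1R,2S,4aS,8aS)-1,2,4a,5-tetramethyl-1,2,3,4,4a,7,8,8a-octahydronaphthalene-2-carboxylate
Conditions: H2 (1 atm), PtO2 (5 mol %), EtOAc, 0 °C → rt, stopped after one equivalent
Reagents that add atoms: none
Why: Heterogeneous hydrogenation takes the 1,1-disubstituted exocyclic alkene before the trisubstituted ring alkene shielded by C4a, and hydrogen arrives from the α face (the equatorial side, normal for methylenecyclohexanes and reinforced by the syn-axial C4a methyl on the β face), which leaves the C1 methyl axial and β.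

Step 14
Reactants: 18 ethyl (1R,2S,4aS,8aS)-1,2,4a,5-tetramethyl-1,2,3,4,4a,7,8,8a-octahydronaphthalene-2-carboxylate
Product: 19 [(1R,2S,4aS,8aS)-1,2,4a,5-tetramethyl-1,2,3,4,4a,7,8,8a-octahydronaphthalen-2-yl]methanol
Conditions: LiAlH4, Et2O, reflux; H2O
Reagents that add atoms: none
Why: LiAlH4 reduction of a hindered ester to the neopentyl-type primary alcohol touches neither the alkene nor any stereocentre.

Step 15
Reactants: 19 [(1R,2S,4aS,8aS)-1,2,4a,5-tetramethyl-1,2,3,4,4a,7,8,8a-octahydronaphthalen-2-yl]methanol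
Product: 20 (1R,2S,4aS,8aS)-2-(iodomethyl)-1,2,4a,5-tetramethyl-1,2,3,4,4a,7,8,8a-octahydronaphthalene
Conditions: I2, PPh3, imidazole, toluene, 90 °C
Reagents that add atoms: iodine, II
Why: Appel-type iodination works on neopentyl-type alcohols on heating because iodide displaces the oxyphosphonium group directly, without a cation that could rearrange.

Step 16
Reactants: 21 methyl (3E)-2-oxo-4-phenylbut-3-enoate; 22 acetone
Product: 23 methyl (2R,3E)-2-hydroxy-2-(2-oxopropyl)-4-phenylbut-3-enoate
Conditions: 9-amino-9-deoxy-epi-quinine (10 mol %), 4-nitrobenzoic acid (20 mol %), acetone, 0 °C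
Reagents that add atoms: none
Why: Primary-amine (enamine) catalysed aldol addition of acetone to a β,γ-unsaturated α-keto ester is a known enantioselective reaction in which the protonated quinuclidine binds the keto ester and fixes the face that is attacked, which sets C1′ as R.

Step 17
Reactants: 23 methyl (2R,3E)-2-hydroxy-2-(2-oxopropyl)-4-phenylbut-3-enoate
Product: 24 methyl (2R,3E)-2-(TBS-oxy)-2-(2-oxopropyl)-4-phenylbut-3-enoate
Conditions: TBSOTf, 2,6-lutidine, CH2Cl2, −20 → 0 °C
Reagents that add atoms: tert-butyldimethylsilyl trifluoromethanesulfonate, CC(C)(C)[Si](C)(C)OS(=O)(=O)C(F)(F)F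
Why: Silylation of the tertiary alcohol by the silyl triflate blocks retro-aldol cleavage and installs the bulky group that later steers the conjugate addition.

Step 18
Reactants: 24 methyl (2R,3E)-2-(TBS-oxy)-2-(2-oxopropyl)-4-phenylbut-3-enoate
Product: 25 methyl (2R)-2-(TBS-oxy)-2-formyl-4-oxopentanoate
Conditions: O3, CH2Cl2, −78 °C; Me2S, −78 °C → rt
Reagents that add atoms: ozone, [O-][O+]=O
Why: Ozonolysis cleaves the only C=C bond, and reductive work-up gives the non-enolisable aldehyde.

Step 19
Reactants: 25 methyl (2R)-2-(TBS-oxy)-2-formyl-4-oxopentanoate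
Product: 26 methyl (1R)-1-(TBS-oxy)-4-oxocyclopent-2-ene-1-carboxylate
Conditions: dibenzylammonium trifluoroacetate (20 mol %), benzene, 50 °C
Reagents that add atoms: none
Why: Amine-salt catalysed intramolecular aldol condensation of a 1,4-keto aldehyde closes the cyclopentenone (only the methyl group can reach the aldehyde through a five-membered ring), and the mild conditions avoid loss of the β-silyloxy group.

Step 20
Reactants: 20 (1R,2S,4aS,8aS)-2-(iodomethyl)-1,2,4a,5-tetramethyl-1,2,3,4,4a,7,8,8a-octahydronaphthalene; 26 methyl (1R)-1-(TBS-oxy)-4-oxocyclopent-2-ene-1-carboxylate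
Product: 28 methyl (1R,2R)-1-(TBS-oxy)-2-Dm-4-(TMS-oxy)cyclopent-3-ene-1-carboxylate, via decalinylmethylmagnesium iodide 27 (not isolated)
Conditions: 20, Mg, Et2O, reflux; then 26, CuBr·SMe2 (10 mol %), TMSCl, DMPU, THF, −78 → −40 °C
Reagents that add atoms: chlorotrimethylsilane, C[Si](C)(C)Cl
Why: In this copper-catalysed, TMSCl-accelerated conjugate addition the Grignard reagent attacks C2′ anti to the bulky allylic silyloxy group (the steric and stereoelectronic preference known from 4-silyloxycyclopentenones), which sets C2′ trans to oxygen, and silyl trapping fixes the enolate regiochemistry before it can expel the silyloxy group.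

Step 21
Reactants: 28 methyl (1R,2R)-1-(TBS-oxy)-2-Dm-4-(TMS-oxy)cyclopent-3-ene-1-carboxylate
Product: 30 methyl (1R,2R,3R)-1-(TBS-oxy)-2-Dm-3-hydroxy-4-oxocyclopentane-1-carboxylate, via trimethylsilyloxy ketone 29 (not isolated)
Conditions: mCPBA (1.0 equiv), CH2Cl2, −20 °C; 1 M HCl, THF, 0 °C
Reagents that add atoms: 3-chloroperoxybenzoic acid, O=C(OO)c1cccc(Cl)c1
Why: In this Rubottom oxidation the silyl enol ether is far more electron-rich than the hindered trisubstituted ring alkene, so one equivalent of peracid oxidises only C3′ (from the face away from the C2′ substituent), and the new carbinol centre is removed in the next step.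

Step 22
Reactants: 30 methyl (1R,2R,3R)-1-(TBS-oxy)-2-Dm-3-hydroxy-4-oxocyclopentane-1-carboxylate
Product: 32 methyl (1R,2S)-1-(TBS-oxy)-2-Dm-4-hydroxy-3-oxocyclopent-4-ene-1-carboxylate, via 1,2-dione 31 (not isolated)
Conditions: Dess–Martin periodinane, CH2Cl2, 0 °C → rt
Reagents that add atoms: none
Why: Dess–Martin oxidation of an acyloin gives the 1,2-dione, which should enolise at the accessible C5′ methylene and not at the crowded tertiary C2′–H, so C2′ is kept.

Step 23
Reactants: 32 methyl (1R,2S)-1-(TBS-oxy)-2-Dm-4-hydroxy-3-oxocyclopent-4-ene-1-carboxylate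
Product: 33 methyl (1R,2S)-1-(TBS-oxy)-2-Dm-4-methoxy-3-oxocyclopent-4-ene-1-carboxylate
Conditions: TMSCHN2, toluene–MeOH 4:1, 0 °C
Reagents that add atoms: (trimethylsilyl)diazomethane, C[Si](C)(C)C=[N+]=[N-]
Why: O-Methylation of the acidic diosphenol by diazomethane generated in situ runs under neutral conditions, so neither C2′ epimerisation nor re-equilibration through the dione is triggered.

Step 24
Reactants: 33 methyl (1R,2S)-1-(TBS-oxy)-2-Dm-4-methoxy-3-oxocyclopent-4-ene-1-carboxylate
Product: 34 dysidenone B, methyl (1R,2S)-1-hydroxy-2-Dm-4-methoxy-3-oxocyclopent-4-ene-1-carboxylate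
Conditions: HF·pyridine, THF, 0 °C → rt
Reagents that add atoms: none
Why: Fluoride-mediated desilylation under mildly acidic conditions frees the tertiary alcohol without the base that would open the β-hydroxy ketone by retro-aldol reaction or epimerise C2′.

Compound list
1 | but-3-yn-1-ol | C#CCCO | starting material
2 | pent-2-yne-1,5-diol | OCC#CCCO | intermediate
3 | alkenylmagnesium bromide of 2-methylpent-2-ene-1,5-diol bis(bromomagnesium alkoxide), Mg on C3 cis to C1 | Br[Mg]OC/C(C)=C(\[Mg]Br)CCO[Mg]Br | intermediate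
4 | (2Z)-3-iodo-2-methylpent-2-ene-1,5-diol | OC/C(C)=C(\I)CCO | intermediate
5 | (2E)-2,3-dimethylpent-2-ene-1,5-diol | OC/C(C)=C(\C)CCO | intermediate
6 | (2E)-5-hydroxy-2,3-dimethylpent-2-enal | O=C/C(C)=C(\C)CCO | intermediate
7 | (3E)-3,4-dimethylhexa-3,5-dien-1-ol | C=C/C(C)=C(\C)CCO | intermediate
8 | (3E)-6-iodo-3,4-dimethylhexa-1,3-diene | C=C/C(C)=C(\C)CCI | intermediate
9 | ethyl (3R)-3-hydroxybutanoate | CCOC(=O)C[C@@H](C)O | starting material
10 | ethyl (2R,5E)-2-[(1R)-1-hydroxyethyl]-5,6-dimethylocta-5,7-dienoate | CCOC(=O)[C@H](CC/C(C)=C(\C)C=C)[C@@H](C)O | intermediate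
11 | ethyl (2S,5E)-2-[(1R)-1-hydroxyethyl]-2,5,6-trimethylocta-5,7-dienoate | CCOC(=O)[C@@](C)(CC/C(C)=C(\C)C=C)[C@@H](C)O | intermediate
12 | ethyl (2S,5E)-2-acetyl-2,5,6-trimethylocta-5,7-dienoate | CCOC(=O)[C@@](C)(CC/C(C)=C(\C)C=C)C(C)=O | intermediate
13 | ethyl (2S,5E)-2-[3-(dimethylamino)propanoyl]-2,5,6-trimethylocta-5,7-dienoate | CCOC(=O)[C@@](C)(CC/C(C)=C(\C)C=C)C(=O)CCN(C)C | intermediate
14 | N-methyl ammonium iodide of 13 | CCOC(=O)[C@@](C)(CC/C(C)=C(\C)C=C)C(=O)CC[N+](C)(C)C.[I-] | intermediate
15 | ethyl (2S,5E)-2-acryloyl-2,5,6-trimethylocta-5,7-dienoate | C=CC(=O)[C@@](C)(C(=O)OCC)CC/C(C)=C(\C)C=C | intermediate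
16 | ethyl (2S,4aS,8aR)-2,4a,5-trimethyl-1-oxo-1,2,3,4,4a,7,8,8a-octahydronaphthalene-2-carboxylate | CCOC(=O)[C@@]1(C)CC[C@]2(C)C(C)=CCC[C@H]2C1=O | intermediate
17 | ethyl (2S,4aS,8aS)-2,4a,5-trimethyl-1-methylidene-1,2,3,4,4a,7,8,8a-octahydronaphthalene-2-carboxylate | CCOC(=O)[C@@]1(C)CC[C@]2(C)C(C)=CCC[C@H]2C1=C | intermediate
18 | ethyl (1R,2S,4aS,8aS)-1,2,4a,5-tetramethyl-1,2,3,4,4a,7,8,8a-octahydronaphthalene-2-carboxylate | CCOC(=O)[C@@]1(C)CC[C@]2(C)C(C)=CCC[C@H]2[C@H]1C | intermediate
19 | [(1R,2S,4aS,8aS)-1,2,4a,5-tetramethyl-1,2,3,4,4a,7,8,8a-octahydronaphthalen-2-yl]methanol | OC[C@@]1(C)CC[C@]2(C)C(C)=CCC[C@H]2[C@H]1C | intermediate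
20 | (1R,2S,4aS,8aS)-2-(iodomethyl)-1,2,4a,5-tetramethyl-1,2,3,4,4a,7,8,8a-octahydronaphthalene | IC[C@@]1(C)CC[C@]2(C)C(C)=CCC[C@H]2[C@H]1C | intermediate
21 | methyl (3E)-2-oxo-4-phenylbut-3-enoate | COC(=O)C(=O)/C=C/c1ccccc1 | starting material
22 | acetone | CC(C)=O | starting material
23 | methyl (2R,3E)-2-hydroxy-2-(2-oxopropyl)-4-phenylbut-3-enoate | COC(=O)[C@@](O)(CC(C)=O)/C=C/c1ccccc1 | intermediate
24 | methyl (2R,3E)-2-(TBS-oxy)-2-(2-oxopropyl)-4-phenylbut-3-enoate | COC(=O)[C@@](O[Si](C)(C)C(C)(C)C)(CC(C)=O)/C=C/c1ccccc1 | intermediate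
25 | methyl (2R)-2-(TBS-oxy)-2-formyl-4-oxopentanoate | COC(=O)[C@@](O[Si](C)(C)C(C)(C)C)(CC(C)=O)C=O | intermediate
26 | methyl (1R)-1-(TBS-oxy)-4-oxocyclopent-2-ene-1-carboxylate | COC(=O)[C@@]1(O[Si](C)(C)C(C)(C)C)CC(=O)C=C1 | intermediate
27 | {[(1R,2S,4aS,8aS)-1,2,4a,5-tetramethyl-1,2,3,4,4a,7,8,8a-octahydronaphthalen-2-yl]methyl}magnesium iodide | I[Mg]C[C@@]1(C)CC[C@]2(C)C(C)=CCC[C@H]2[C@H]1C | intermediate
28 | methyl (1R,2R)-1-(TBS-oxy)-2-Dm-4-(TMS-oxy)cyclopent-3-ene-1-carboxylate | COC(=O)[C@@]1(O[Si](C)(C)C(C)(C)C)CC(O[Si](C)(C)C)=C[C@H]1C[C@@]1(C)CC[C@]2(C)C(C)=CCC[C@H]2[C@H]1C | intermediate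
29 | methyl (1R,2R,3R)-1-(TBS-oxy)-2-Dm-4-oxo-3-(TMS-oxy)cyclopentane-1-carboxylate | COC(=O)[C@@]1(O[Si](C)(C)C(C)(C)C)CC(=O)[C@H](O[Si](C)(C)C)[C@H]1C[C@@]1(C)CC[C@]2(C)C(C)=CCC[C@H]2[C@H]1C | intermediate
30 | methyl (1R,2R,3R)-1-(TBS-oxy)-2-Dm-3-hydroxy-4-oxocyclopentane-1-carboxylate | COC(=O)[C@@]1(O[Si](C)(C)C(C)(C)C)CC(=O)[C@H](O)[C@H]1C[C@@]1(C)CC[C@]2(C)C(C)=CCC[C@H]2[C@H]1C | intermediate
31 | methyl (1R,2S)-1-(TBS-oxy)-2-Dm-3,4-dioxocyclopentane-1-carboxylate | COC(=O)[C@@]1(O[Si](C)(C)C(C)(C)C)CC(=O)C(=O)[C@H]1C[C@@]1(C)CC[C@]2(C)C(C)=CCC[C@H]2[C@H]1C | intermediate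
32 | methyl (1R,2S)-1-(TBS-oxy)-2-Dm-4-hydroxy-3-oxocyclopent-4-ene-1-carboxylate | COC(=O)[C@@]1(O[Si](C)(C)C(C)(C)C)C=C(O)C(=O)[C@H]1C[C@@]1(C)CC[C@]2(C)C(C)=CCC[C@H]2[C@H]1C | intermediate
33 | methyl (1R,2S)-1-(TBS-oxy)-2-Dm-4-methoxy-3-oxocyclopent-4-ene-1-carboxylate | COC(=O)[C@@]1(O[Si](C)(C)C(C)(C)C)C=C(OC)C(=O)[C@H]1C[C@@]1(C)CC[C@]2(C)C(C)=CCC[C@H]2[C@H]1C | intermediate
34 | dysidenone B, methyl (1R,2S)-1-hydroxy-2-Dm-4-methoxy-3-oxocyclopent-4-ene-1-carboxylate | COC(=O)[C@@]1(O)C=C(OC)C(=O)[C@H]1C[C@@]1(C)CC[C@]2(C)C(C)=CCC[C@H]2[C@H]1C | target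

Total step count: 24. Longest linear sequence: 20 (steps 1–15 and 20–24); steps 16–19 are a side branch.

Steps most likely to fail

Step 11. The tether-endo mode or the unchelated chair may compete with the wanted transition state. The cation-like diene terminus may also lose a proton instead of closing the second bond. The fallback sets out from 15 and comes back at 16.
- Trienone 15 is cyclised without a chelating metal (toluene, BHT, 80–110 °C). The ester, smaller than methyl, can then take the axial site.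
- The ordinary tether-endo chair should lead to the cis-fused ketone ethyl (2S,4aS,8aS)-2,4a,5-trimethyl-1-oxo-1,2,3,4,4a,7,8,8a-octahydronaphthalene-2-carboxylate F1, which has the right C4a and only C8a inverted.
- LDA turns it into the lithium C1–C8a enolate F2. Protonation at −78 °C by a hindered phenol, anti to the neighbouring C4a methyl, gives 16, and unchanged cis ketone is recycled.
- C8a is then set after the cycloaddition and not in it.

Step 13. Facial selectivity may be poor because the axial C2 methyl also hinders the α face. The exocyclic double bond may migrate into the ring on the metal surface, and over-reduction of C5=C6 may set in. The fallback sets out from 17 and comes back at 19.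
- Hydroboration with the much larger 9-BBN (THF, 60 °C) places boron on the CH2 terminus and hydrogen on C1 without alkene migration.
- After oxidation (NaBO3), the β-hydroxymethyl group closes onto the cis ester to give the cis-fused γ-lactone between C1–CH2O and the C2 carboxyl group F3. Only the wanted C1 epimer lactonises readily, which allows separation.
- TMSCl–NaI (MeCN, 60 °C) opens the lactone at CH2–O to (1R,2S,4aS,8aS)-1-(iodomethyl)-2,4a,5-trimethyl-1,2,3,4,4a,7,8,8a-octahydronaphthalene-2-carboxylic acid F4.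
- LiAlH4 reduces both C–I and CO2H, which gives 19.

Step 22. The 1,2-dione may enolise toward C2′, which would scramble that centre and lead to the isomeric diosphenol. The fallback sets out from 30 and comes back at 33, and it never passes through a free dione.
- Ketol 30 is ketalised (HC(OMe)3, MeOH, camphorsulfonic acid cat.) to methyl (1R,2R,3R)-1-(TBS-oxy)-2-Dm-3-hydroxy-4,4-dimethoxycyclopentane-1-carboxylate F5.
- Dess–Martin oxidation gives methyl (1R,2S)-1-(TBS-oxy)-2-Dm-4,4-dimethoxy-3-oxocyclopentane-1-carboxylate F6.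
- Catalytic TsOH in warm benzene removes one methanol toward C5′, the only neighbouring carbon that bears hydrogen, to give 33.

Further compounds
F1 | step 11 | ethyl (2S,4aS,8aS)-2,4a,5-trimethyl-1-oxo-1,2,3,4,4a,7,8,8a-octahydronaphthalene-2-carboxylate (cis-fused C8a epimer of 16) | CCOC(=O)[C@@]1(C)CC[C@]2(C)C(C)=CCC[C@@H]2C1=O
F2 | step 11 | lithium C1–C8a enolate of F1 and 16 | CCOC(=O)[C@@]1(C)CC[C@]2(C)C(C)=CCCC2=C1[O-].[Li+]
F3 | step 13 | cis-fused γ-lactone between C1–CH2O and the C2 carboxyl group, other centres as in 18 | O=C3[C@@]1(C)CC[C@]2(C)C(C)=CCC[C@H]2[C@H]1CO3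
F4 | step 13 | (1R,2S,4aS,8aS)-1-(iodomethyl)-2,4a,5-trimethyl-1,2,3,4,4a,7,8,8a-octahydronaphthalene-2-carboxylic acid | OC(=O)[C@@]1(C)CC[C@]2(C)C(C)=CCC[C@H]2[C@H]1CI
F5 | step 22 | methyl (1R,2R,3R)-1-(TBS-oxy)-2-Dm-3-hydroxy-4,4-dimethoxycyclopentane-1-carboxylate | COC(=O)[C@@]1(O[Si](C)(C)C(C)(C)C)CC(OC)(OC)[C@H](O)[C@H]1C[C@@]1(C)CC[C@]2(C)C(C)=CCC[C@H]2[C@H]1C
F6 | step 22 | methyl (1R,2S)-1-(TBS-oxy)-2-Dm-4,4-dimethoxy-3-oxocyclopentane-1-carboxylate | COC(=O)[C@@]1(O[Si](C)(C)C(C)(C)C)CC(OC)(OC)C(=O)[C@H]1C[C@@]1(C)CC[C@]2(C)C(C)=CCC[C@H]2[C@H]1C
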